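## Analysis of the target

CNP0256302.0 (compound 26) has six rings. Ring A, a 3,5-dihydroxyphenyl group, is bound through an ether oxygen to B1 of ring B. Ring B is fused through the 1,4-dioxin ring C to ring D, which forms a dibenzofuran with furan ring E and ring F. The locants used below are: ring B, B1 (O–ring A), B2 (OH), B3 (H), B4 (OH), B5 and B6 (dioxin oxygens); ring D, D1 (dioxin oxygen from B6), D2 (OH), D3 (H), D4 (furan oxygen), D5 (bond to ring F), D6 (dioxin oxygen from B5); ring F carries two hydroxyls meta to each other. There is no stereocentre, so every selectivity problem is one of constitution. The seven free phenols, the para-dioxygenated (hydroquinone-type) ring B and the two phloroglucinol-type rings A and F make the compound sensitive to oxidants and electrophiles, so the free phenols should appear only in the last step. The difficulty is ring B: five oxygens in three different roles on one benzene ring, with the dioxin oriented so that the B5 oxygen goes to the bay carbon D6. Electrophilic substitution on such rings cannot be expected to place these groups selectively. The strategy rests on the sequence B2–B1–B6–B5 (four contiguous oxygenated carbons with para-related ends) followed by B4 (O) and B3 (H). This is the pattern produced when a squarate-derived 4-(1-alkoxyvinyl)-4-oxycyclobutenone opens and recloses: B2 is the former carbonyl carbon, B1 and B6 the two olefinic squarate carbons, B5 the carbinol carbon, and B4/B3 the vinyl ether carbons.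

## Retrosynthetic reasoning

**26 to 25.** The five O–methyl bonds and the O–ethyl bond at B4 are put back; the B2 hydroxyl stays free. Forward, a Lewis acid cleaves only alkyl–oxygen bonds, and the diaryl ether, dioxin and furan C–O bonds have no alkyl carbon to attack. This keeps the oxidation-prone heptaphenol out of the route until the end.

**25 to 24.** Three chlorine atoms are placed on ring A, ortho and para to its ether oxygen. They are spectators added on purpose. They make the ring A phenoxide a better leaving group than the dibenzofuranolate, which is needed two disconnections further back, and they block the ortho carbons of ring A. Forward, hydrogenolysis removes them once the last halogen-dependent step is over.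

**24 to 22.** The dioxin C–O bond between the B5 oxygen and D6 is cut. This gives 22, in which the dibenzofuran hangs on the B6 oxygen, bromine sits on the bay carbon D6 and the B5 oxygen carries a silyl group. This bond is chosen because the B5 oxygen is the one the ring-forming step delivers in protected form, while the B6 oxygen can be carried in as an aryl ether. Forward, fluoride frees the B5 phenolate and copper-catalysed etherification closes the six-membered ring.

**22 to 19 (key disconnection).** Ring B is opened between B2 and B3 and folded back to cyclobutenone 19. In 19, B2 is the carbonyl carbon, B1 and B6 are the olefinic carbons bearing the ring A aryloxy and the dibenzofuranyloxy groups, B5 is the silyloxy-bearing sp3 carbon, and B4/B3 are the 1-ethoxyvinyl group. All five oxygens of ring B, including both aryl ether bonds, are in place before the ring exists, so no substitution on an electron-rich arene is needed. The step also leaves B2 (free OH), B5 (silyl ether) and B4 (ethyl ether) differentiated. Compounds 19 and 22 are the cyclobutenone and the ring B hydroquinone of this plan, carried with a triethylsilyl group on the carbinol oxygen and three chlorines on ring A. Forward, the four-membered ring must open with the vinyl group turned inward and the ketene must close onto the vinyl CH2.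

**19 to 18 and 9.** The bond between C3 of the cyclobutenone and the dibenzofuranyl oxygen is cut. In a 4-oxycyclobutenone only C3 is a vinylogous ester carbon, so a phenoxide can replace only the aryloxy group next to the carbinol carbon. The dibenzofuran is thereby placed by constitution. The shorter order, adding the vinyl nucleophile to an unsymmetrical diaryl squarate, is not used as the main line. It would need the nucleophile to choose the carbonyl beside the dibenzofuranyloxy carbon. The ortho bromine makes that oxygen the poorer donor and that side the more hindered, so the choice cannot be relied on, and the wrong choice gives an isomeric ring B.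

**18 to 14 and 15 (through 16).** The bond between the carbinol carbon and the vinyl group is cut. Because 14 is a symmetrical diester, the organolithium 16 made from 15 has no regiochemical choice.

**14 to 13 and 11; 13 to 12; 11 to 10.** The two aryl–oxygen bonds of 14 are cut to the dichloride 13 of squaric acid 12 and two molecules of phenol 11, which comes from 10 by exhaustive chlorination.

**9 back to 1.** The isopropyl ether 8 protects the one hydroxyl that must be freed selectively. The biaryl bond between D5 and ring F is cut to diaryl ether 7, which has iodine on the future D5 and the bromine next to it. Ring F is symmetrical and needs no handle, but the two carbons of ring D ortho to the ether oxygen must be told apart, hence the iodine. Ether 7 comes from phenol 5 and boronic acid 6 by an oxidative copper coupling that leaves both halogens alone. Phenol 5 comes from aldehyde 3 (formyl to hydroxyl), 3 from 2 (iodination) and 2 from 1. Compound 1 already has Br, OH and OMe in the contiguous order needed for D6, D1 and D2, and its formyl carbon becomes the furan oxygen carbon D4. A 3,4,5-trioxygenated phenol would not serve as ring D, because it would put an oxygen where the bromine has to be.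

## Alternatives that were turned down

**Alternative 1:** The furan ring E and the bond from D5 to ring F are cut. Ring F then comes from phloroglucinol A3, used as its triketone tautomer, and the rest is the tetracyclic O-aryl hydroxylamine A2 (rings A to D as pentamethyl ether, O–NH2 on D4). Forward, a strong sulfonic acid condenses A2 with A3 to an O-aryl oxime ether, a [3,3]-sigmatropic shift makes the D5–carbon bond, and the freed ring D phenol closes the furan with loss of ammonia to give A1.
- For: ring F needs no protecting groups, A3 is symmetrical, no metal or halogen is needed, and rings E and F are attached more convergently than by the six-step dibenzofuran synthesis of the chosen route. On that point it is the stronger plan.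
- Against: the oxygen on D4 has two free ortho carbons, D3 and D5, and the shift must go to the more crowded D5. The N–O bond on so electron-rich a ring is fragile. Hot acid and A3 invite C-alkylation and oligomers. Above all, A2 already contains ring B and the dioxin, so the hard part of the target must be solved beforehand by other chemistry.
- Comparison: the chosen route spends its key step on that hard part and fixes the ring D regiochemistry with halogens placed on compound 1, not with a preference between two ortho carbons.

**Alternative 2:** The hydroxyl C–O bonds at B2 and B4 are traced back to formyl groups, that is to dialdehyde A5. Its acceptor groups lie ortho and para to B1 and B5 and open those positions to nucleophilic aromatic substitution. Forward, a peracid converts both formyl groups into formates by aryl migration (Baeyer–Villiger oxidation) and mild base gives diphenol A4, one global demethylation away from the target.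
- For: every bond-forming step is an ordinary, predictable reaction, the sites of substitution are dictated by the acceptor groups, and no strained, heat-sensitive intermediate is needed. Step for step it is the more reliable plan.
- Against: B6 is meta to both formyl groups and gets no activation, so the third aryl–oxygen bond still needs copper or an oxygen present from the outset. Three different oxygen nucleophiles must enter in a controlled order, the double oxidation must spare rings A and F, and the sequence is longer.
- Comparison: the chosen strategy forms all five C–O bonds of ring B before the ring exists and differentiates B2 from B4 at no extra cost, in one thermal step. It gives up the predictability of the individual steps that lead from A5 to A4.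

**Alternative 3:** Only the dioxin bond from B5 to the oxygen on D6 is cut. This gives the open diaryl ether A7, with a free phenol at B2, hydrogen at B5 and a free hydroxyl at D6. Forward, a hypervalent iodine oxidant in a fluorinated alcohol oxidises the ring B phenol, and the D6 hydroxyl adds to B5, para to it, closing the dioxin to A6.
- For: it mirrors the likely biosynthesis, needs no halogen on ring D (so no bay-region bromide and no copper step) and is the shortest of the four plans. In step economy it clearly beats the chosen route.
- Against: A7 has two free phenols and three very electron-rich rings. The ring D phenol has a free para carbon (D3) and is itself a substrate for oxidative dearomatisation. B5 is flanked by two oxygen-bearing carbons, so attack at B1 or by solvent competes. A6, a para-alkoxyphenol, is more easily oxidised than A7.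
- Comparison: the chosen strategy never exposes an electron-rich phenol to an oxidant and fixes every oxygen by constitution, at the price of more steps.

Key step: step 12

Assumption: the target has no stereocentre; compounds 17, 18 and 19 have one stereocentre at the carbinol carbon, are handled as racemates, and lose it in step 12.

## Route

Step 1
Reactants: 1 5-bromovanillin (3-bromo-4-hydroxy-5-methoxybenzaldehyde)
Product: 2 3-bromo-5-methoxy-4-(propan-2-yloxy)benzaldehyde
Conditions: 2-bromopropane, K2CO3, DMF, 60 °C
Reagents that add atoms: 2-bromopropane, CC(C)Br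
Why: Williamson ether synthesis; the acidic phenol between Br and OMe is deprotonated by K2CO3 and alkylated by the secondary bromide. The isopropyl group is chosen because BCl3 later removes it without touching methyl ethers.

Step 2
Reactants: 2 3-bromo-5-methoxy-4-(propan-2-yloxy)benzaldehyde
Product: 3 3-bromo-2-iodo-5-methoxy-4-(propan-2-yloxy)benzaldehyde
Conditions: NIS, CF3CO2H, MeCN, rt, dark
Reagents that add atoms: N-iodosuccinimide, O=C1CCC(=O)N1I
Why: Electrophilic aromatic iodination at the only free carbon para to the methoxy group (between CHO and Br), the same carbon that takes the second bromine when 1 is brominated further. The other free carbon is only ortho to methoxy.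

Step 3
Reactants: 3 3-bromo-2-iodo-5-methoxy-4-(propan-2-yloxy)benzaldehyde
Product: 5 3-bromo-2-iodo-5-methoxy-4-(propan-2-yloxy)phenol, via aryl formate 4 (not isolated)
Conditions: mCPBA, CH2Cl2, 0 °C to rt; then K2CO3 (0.2 equiv), MeOH, rt
Reagents that add atoms: 3-chloroperbenzoic acid (mCPBA), OOC(=O)c1cccc(Cl)c1
Why: Baeyer–Villiger oxidation of an electron-rich benzaldehyde (Dakin-type); the aryl group, with the alkoxy group para to the formyl carbon, migrates to oxygen and the formate 4 is methanolysed. The aryl iodide and bromide should survive the unacidified peracid.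

Step 4
Reactants: 5 3-bromo-2-iodo-5-methoxy-4-(propan-2-yloxy)phenol; 6 (3,5-dimethoxyphenyl)boronic acid
Product: 7 3-bromo-1-(3,5-dimethoxyphenoxy)-2-iodo-5-methoxy-4-(propan-2-yloxy)benzene
Conditions: Cu(OAc)2 (20 mol%), pyridine, 4 Å molecular sieves, O2 (1 atm), CH2Cl2, rt
Reagents that add atoms: none
Why: Chan–Lam coupling; the phenol is O-arylated by the boronic acid under divalent copper and oxygen at room temperature, where neither the C–I nor the C–Br bond reacts. A halide-based Ullmann coupling would not leave these halogens alone.

Step 5
Reactants: 7 3-bromo-1-(3,5-dimethoxyphenoxy)-2-iodo-5-methoxy-4-(propan-2-yloxy)benzene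
Product: 8 1-bromo-3,7,9-trimethoxy-2-(propan-2-yloxy)dibenzo[b,d]furan
Conditions: Pd(OAc)2 (5 mol%), PPh3 (10 mol%), Ag2CO3 (0.6 equiv), pivalic acid (30 mol%), DMA, 90 °C
Reagents that add atoms: none
Why: Intramolecular direct arylation; zerovalent palladium inserts into C–I much faster than into the neighbouring C–Br, and carboxylate-assisted C–H cleavage at the ring F carbon ortho to the ether oxygen closes the five-membered ring. Ring F is symmetrical, so both such carbons give the same product, and Ag2CO3 removes iodide so the temperature can stay low enough to spare the bromide.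

Step 6
Reactants: 8 1-bromo-3,7,9-trimethoxy-2-(propan-2-yloxy)dibenzo[b,d]furan
Product: 9 1-bromo-3,7,9-trimethoxydibenzo[b,d]furan-2-ol
Conditions: BCl3, CH2Cl2, −78 to 0 °C; then H2O
Reagents that add atoms: none
Why: Lewis-acid dealkylation; BCl3 cleaves the secondary isopropyl aryl ether much faster than methyl aryl ethers, so only the hydroxyl next to the bromine is freed.

Step 7
Reactants: 10 3,5-dimethoxyphenol
Product: 11 2,4,6-trichloro-3,5-dimethoxyphenol
Conditions: SO2Cl2 (3.05 equiv), CH2Cl2–Et2O, 0 °C to rt
Reagents that add atoms: sulfuryl chloride, O=S(=O)(Cl)Cl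
Why: Electrophilic aromatic chlorination of the three carbons ortho and para to the hydroxyl, each activated by three oxygens; three equivalents are used to stop before dienone formation. The chlorines make this phenol the better leaving group in step 11 and are removed in step 14.

Step 8
Reactants: 12 squaric acid (3,4-dihydroxycyclobut-3-ene-1,2-dione)
Product: 13 squaric acid dichloride (3,4-dichlorocyclobut-3-ene-1,2-dione)
Conditions: (COCl)2, DMF (cat.), CH2Cl2, reflux
Reagents that add atoms: oxalyl chloride, O=C(Cl)C(=O)Cl
Why: Conversion of a vinylogous carboxylic acid into its chloride with oxalyl chloride under DMF catalysis (Vilsmeier-type activation), the standard preparation of this dichloride.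

Step 9
Reactants: 13 squaric acid dichloride; 11 2,4,6-trichloro-3,5-dimethoxyphenol (2 equiv)
Product: 14 3,4-bis(2,4,6-trichloro-3,5-dimethoxyphenoxy)cyclobut-3-ene-1,2-dione
Conditions: iPr2NEt (2.1 equiv), CH2Cl2, −20 to 0 °C
Reagents that add atoms: none
Why: Twofold addition–elimination at the chlorine-bearing carbons (vinylogous acyl substitution), the usual route to diaryl squarates. The product is symmetrical, so its two carbonyl groups are equivalent.

Step 10
Reactants: 15 ethyl vinyl ether (ethoxyethene); 14 3,4-bis(2,4,6-trichloro-3,5-dimethoxyphenoxy)cyclobut-3-ene-1,2-dione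
Product: 18 rac-4-(1-ethoxyethenyl)-2,3-bis(2,4,6-trichloro-3,5-dimethoxyphenoxy)-4-(triethylsilyloxy)cyclobut-2-en-1-one, via 1-ethoxyvinyllithium 16 (not isolated), via lithium alkoxide 17 (not isolated)
Conditions: 15, tBuLi, THF, −78 to 0 °C; then 14, THF, −78 °C; then Et3SiCl, −78 to −20 °C
Reagents that add atoms: chlorotriethylsilane, CC[Si](Cl)(CC)CC
Why: α-Lithiation of the enol ether, 1,2-addition of the organolithium to a squarate carbonyl at −78 °C and O-silylation of the alkoxide, the standard entry to 4-substituted 4-silyloxycyclobutenones. Because 14 is symmetrical the addition has no regiochemical choice; the new stereocentre forms as a racemate and disappears in step 12.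

Step 11
Reactants: 18 rac-4-(1-ethoxyethenyl)-2,3-bis(2,4,6-trichloro-3,5-dimethoxyphenoxy)-4-(triethylsilyloxy)cyclobut-2-en-1-one; 9 1-bromo-3,7,9-trimethoxydibenzo[b,d]furan-2-ol
Product: 19 rac-3-[(1-bromo-3,7,9-trimethoxydibenzo[b,d]furan-2-yl)oxy]-4-(1-ethoxyethenyl)-2-(2,4,6-trichloro-3,5-dimethoxyphenoxy)-4-(triethylsilyloxy)cyclobut-2-en-1-one
Conditions: Cs2CO3 (1.1 equiv), DMF, 0 °C to rt
Reagents that add atoms: none
Why: Addition–elimination at the β-carbon of the enone (vinylogous transesterification), known for 3-alkoxy- and 3-halocyclobutenones and for squarate esters. C3 is the only vinylogous ester carbon, so only its aryloxy group can be replaced, and the exchange is driven because the trichlorophenolate (estimated to be two to three pKa units more stable) is the better leaving group. The dibenzofuranyloxy group therefore ends next to the carbinol carbon by constitution, not by a selectivity.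

Step 12
Reactants: 19 rac-3-[(1-bromo-3,7,9-trimethoxydibenzo[b,d]furan-2-yl)oxy]-4-(1-ethoxyethenyl)-2-(2,4,6-trichloro-3,5-dimethoxyphenoxy)-4-(triethylsilyloxy)cyclobut-2-en-1-one
Product: 22 3-[(1-bromo-3,7,9-trimethoxydibenzo[b,d]furan-2-yl)oxy]-5-ethoxy-2-(2,4,6-trichloro-3,5-dimethoxyphenoxy)-4-(triethylsilyloxy)phenol, via dienylketene 20 (not isolated), via cyclohexadienone 21 (not isolated)
Conditions: toluene (degassed, 0.02 M), 110 °C, Ar
Reagents that add atoms: none
Why: Heating opens the cyclobutenone by conrotatory 4π electrocyclic cleavage of the bond between the carbonyl carbon and the silyloxy-bearing carbon and gives dienylketene 20. The silyloxy donor on the breaking bond turns outward, so the 1-ethoxyvinyl group turns inward and ends cis to the ketene. A thermally allowed 6π electrocyclisation then joins the ketene carbon to the vinyl CH2 and closes the six-membered ring B as dienone 21, and enolisation of its CH2–C=O unit gives phenol 22 with the silyl group still on the para oxygen. The closest known reaction type is the thermal ring expansion of squarate-derived 4-alkenyl-4-hydroxy- or 4-silyloxycyclobutenones to hydroquinones and their monosilyl ethers. No stereocentre is formed and the one at the carbinol carbon is lost. The step needs the inward rotation of the vinyl group, which the oxygen on the same carbon secures, and it needs the ketene to find no other partner: both ortho positions of each aryloxy group are blocked (Cl and Cl, Br and OMe) and the solution is dilute and free of protic nucleophiles. The oxygen pattern of ring B is fixed by the constitution of 19 and cannot be scrambled here.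

Step 13
Reactants: 22 3-[(1-bromo-3,7,9-trimethoxydibenzo[b,d]furan-2-yl)oxy]-5-ethoxy-2-(2,4,6-trichloro-3,5-dimethoxyphenoxy)-4-(triethylsilyloxy)phenol
Product: 24 ring A trichloro pentamethyl B4-O-ethyl ether of 26 with free B2 hydroxyl (dioxin closed), via caesium phenolate 23 (not isolated)
Conditions: CsF (2.5 equiv), CuI (10 mol%), N,N-dimethylglycine (20 mol%), DMF (degassed), 90 °C, Ar
Reagents that add atoms: none
Why: Fluoride cleaves the aryl silyl ether and gives the caesium phenolate 23 at B5 only; intramolecular Ullmann ether synthesis under monovalent copper then displaces the neighbouring bay-region bromide and closes the six-membered dioxin ring. Aryl chlorides are far less reactive than the bromide under these conditions, and the B2 hydroxyl stays largely protonated.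

Step 14
Reactants: 24 ring A trichloro pentamethyl B4-O-ethyl ether of 26 with free B2 hydroxyl
Product: 25 pentamethyl B4-O-ethyl ether of 26 with free B2 hydroxyl (methyl on both ring A oxygens, on the D2 oxygen and on both ring F oxygens)
Conditions: H2 (1 atm), Pd/C (10 wt% Pd), Et3N, EtOAc–MeOH, 40 °C
Reagents that add atoms: none
Why: Catalytic hydrodehalogenation; aryl chlorides are hydrogenolysed over palladium on carbon with an amine that takes up HCl. Aryl ethers, the dioxin and the furan are inert.

Step 15
Reactants: 25 pentamethyl B4-O-ethyl ether of 26 with free B2 hydroxyl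
Product: 26 CNP0256302.0 (ring B with O-(3,5-dihydroxyphenyl) at B1 and OH at B2 and B4, fused through the dioxin oxygens B5–O–D6 and B6–O–D1 to the dibenzofuran with OH at D2 and two OH on ring F)
Conditions: BBr3 (excess), CH2Cl2, −78 °C to rt; then MeOH, H2O
Reagents that add atoms: none
Why: Lewis-acid cleavage of all alkyl aryl ethers (five methyl, one ethyl) by bromide attack at the alkyl carbon. Diaryl ether, dioxin and furan C–O bonds have no alkyl carbon and survive, and the air-sensitive heptaphenol is freed only in this last step.

## Compound list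

1 | 5-bromovanillin (3-bromo-4-hydroxy-5-methoxybenzaldehyde) | O=Cc1cc(Br)c(O)c(OC)c1 | starting material
2 | 3-bromo-5-methoxy-4-(propan-2-yloxy)benzaldehyde | O=Cc1cc(Br)c(OC(C)C)c(OC)c1 | intermediate
3 | 3-bromo-2-iodo-5-methoxy-4-(propan-2-yloxy)benzaldehyde | O=Cc1cc(OC)c(OC(C)C)c(Br)c1I | intermediate
4 | 3-bromo-2-iodo-5-methoxy-4-(propan-2-yloxy)phenyl formate (not isolated) | O=COc1cc(OC)c(OC(C)C)c(Br)c1I | intermediate
5 | 3-bromo-2-iodo-5-methoxy-4-(propan-2-yloxy)phenol | Oc1cc(OC)c(OC(C)C)c(Br)c1I | intermediate
6 | (3,5-dimethoxyphenyl)boronic acid | COc1cc(OC)cc(B(O)O)c1 | starting material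
7 | 3-bromo-1-(3,5-dimethoxyphenoxy)-2-iodo-5-methoxy-4-(propan-2-yloxy)benzene | COc1cc(OC)cc(Oc2cc(OC)c(OC(C)C)c(Br)c2I)c1 | intermediate
8 | 1-bromo-3,7,9-trimethoxy-2-(propan-2-yloxy)dibenzo[b,d]furan | CC(C)Oc1c(OC)cc2oc3cc(OC)cc(OC)c3c2c1Br | intermediate
9 | 1-bromo-3,7,9-trimethoxydibenzo[b,d]furan-2-ol | Oc1c(OC)cc2oc3cc(OC)cc(OC)c3c2c1Br | intermediate
10 | 3,5-dimethoxyphenol | COc1cc(O)cc(OC)c1 | starting material
11 | 2,4,6-trichloro-3,5-dimethoxyphenol | COc1c(Cl)c(O)c(Cl)c(OC)c1Cl | intermediate
12 | squaric acid (3,4-dihydroxycyclobut-3-ene-1,2-dione) | OC1=C(O)C(=O)C1=O | starting material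
13 | squaric acid dichloride (3,4-dichlorocyclobut-3-ene-1,2-dione) | ClC1=C(Cl)C(=O)C1=O | intermediate
14 | 3,4-bis(2,4,6-trichloro-3,5-dimethoxyphenoxy)cyclobut-3-ene-1,2-dione | O=C1C(=O)C(Oc2c(Cl)c(OC)c(Cl)c(OC)c2Cl)=C1Oc1c(Cl)c(OC)c(Cl)c(OC)c1Cl | intermediate
15 | ethyl vinyl ether (ethoxyethene) | C=COCC | starting material
16 | (1-ethoxyethenyl)lithium (not isolated) | [Li]C(=C)OCC | intermediate
17 | racemic lithium 1-(1-ethoxyethenyl)-4-oxo-2,3-bis(2,4,6-trichloro-3,5-dimethoxyphenoxy)cyclobut-2-en-1-olate (not isolated) | [Li]OC1(C(=C)OCC)C(=O)C(Oc2c(Cl)c(OC)c(Cl)c(OC)c2Cl)=C1Oc1c(Cl)c(OC)c(Cl)c(OC)c1Cl | intermediate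
18 | rac-4-(1-ethoxyethenyl)-2,3-bis(2,4,6-trichloro-3,5-dimethoxyphenoxy)-4-(triethylsilyloxy)cyclobut-2-en-1-one | C=C(OCC)C1(O[Si](CC)(CC)CC)C(=O)C(Oc2c(Cl)c(OC)c(Cl)c(OC)c2Cl)=C1Oc1c(Cl)c(OC)c(Cl)c(OC)c1Cl | intermediate
19 | rac-3-[(1-bromo-3,7,9-trimethoxydibenzo[b,d]furan-2-yl)oxy]-4-(1-ethoxyethenyl)-2-(2,4,6-trichloro-3,5-dimethoxyphenoxy)-4-(triethylsilyloxy)cyclobut-2-en-1-one (key-step precursor) | C=C(OCC)C1(O[Si](CC)(CC)CC)C(=O)C(Oc2c(Cl)c(OC)c(Cl)c(OC)c2Cl)=C1Oc1c(OC)cc2oc3cc(OC)cc(OC)c3c2c1Br | intermediate
20 | dienylketene: 3-[(1-bromo-3,7,9-trimethoxydibenzo[b,d]furan-2-yl)oxy]-5-ethoxy-2-(2,4,6-trichloro-3,5-dimethoxyphenoxy)-4-(triethylsilyloxy)hexa-1,3,5-trien-1-one, ethoxyvinyl group cis to the ketene-bearing carbon (not isolated) | O=C=C(Oc1c(Cl)c(OC)c(Cl)c(OC)c1Cl)/C(Oc1c(OC)cc2oc3cc(OC)cc(OC)c3c2c1Br)=C(/O[Si](CC)(CC)CC)C(=C)OCC | intermediate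
21 | 3-[(1-bromo-3,7,9-trimethoxydibenzo[b,d]furan-2-yl)oxy]-5-ethoxy-2-(2,4,6-trichloro-3,5-dimethoxyphenoxy)-4-(triethylsilyloxy)cyclohexa-2,4-dien-1-one (not isolated) | O=C1CC(OCC)=C(O[Si](CC)(CC)CC)C(Oc2c(OC)cc3oc4cc(OC)cc(OC)c4c3c2Br)=C1Oc1c(Cl)c(OC)c(Cl)c(OC)c1Cl | intermediate
22 | 3-[(1-bromo-3,7,9-trimethoxydibenzo[b,d]furan-2-yl)oxy]-5-ethoxy-2-(2,4,6-trichloro-3,5-dimethoxyphenoxy)-4-(triethylsilyloxy)phenol (key-step product) | CCOc1cc(O)c(Oc2c(Cl)c(OC)c(Cl)c(OC)c2Cl)c(Oc2c(OC)cc3oc4cc(OC)cc(OC)c4c3c2Br)c1O[Si](CC)(CC)CC | intermediate
23 | caesium 2-[(1-bromo-3,7,9-trimethoxydibenzo[b,d]furan-2-yl)oxy]-6-ethoxy-4-hydroxy-3-(2,4,6-trichloro-3,5-dimethoxyphenoxy)phenolate (not isolated) | CCOc1cc(O)c(Oc2c(Cl)c(OC)c(Cl)c(OC)c2Cl)c(Oc2c(OC)cc3oc4cc(OC)cc(OC)c4c3c2Br)c1[O-].[Cs+] | intermediate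
24 | ring A trichloro pentamethyl B4-O-ethyl ether of 26 with free B2 hydroxyl | COc1c(Cl)c(OC)c(Cl)c(Oc2c(O)cc(OCC)c3c2Oc2c(OC)cc4oc5cc(OC)cc(OC)c5c4c2O3)c1Cl | intermediate
25 | pentamethyl B4-O-ethyl ether of 26 with free B2 hydroxyl | COc1cc(OC)cc(Oc2c(O)cc(OCC)c3c2Oc2c(OC)cc4oc5cc(OC)cc(OC)c5c4c2O3)c1 | intermediate
26 | CNP0256302.0 | Oc1cc(O)cc(Oc2c(O)cc(O)c3c2Oc2c(O)cc4oc5cc(O)cc(O)c5c4c2O3)c1 | target

## Step count and least certain steps

Total step count: 15. Longest linear sequence: 11 steps (steps 1 to 6, then 11 to 15).

**Step 12 (key step).** The most likely failure is that the dienylketene is consumed before it closes. This could happen through capture by traces of water or silanol, through dimerisation, or through hydrolysis of the acid-sensitive 1-ethoxyvinyl group at 110 °C. Crowding by the two flanking aryloxy groups could also slow the 6π closure enough for decomposition to win. The fallback changes the disconnection of ring B and uses neither chlorine nor a silyl group. It sets out from 13, 9 and 10 and comes back to the route at 25. Dichloride 13 and dibenzofuranol 9 give the monoester chloride F1 (as in the fallback to step 11), and 3,5-dimethoxyphenol 10 with iPr2NEt converts it into the mixed diester F4. (Z)-2-Ethoxyvinyllithium F5, from (Z)-1-bromo-2-ethoxyethene and tBuLi at −78 °C, is added to F4 at −78 °C to give the lithium alkoxide F6 at the carbonyl next to the ring A ether carbon. Aqueous NH4Cl gives the carbinol F7. Heating F7 in toluene opens it to the dienylketene F8, which closes onto the ethoxy-bearing vinyl terminus to the dienone F9 and enolises to the free hydroquinone F10. This is cyclised at once (CuI, N,N-dimethylglycine, Cs2CO3, dioxane, 90 °C, Ar) to 25. The fallback needs the organolithium to take the carbonyl on the less hindered ring A side. That is the direction expected for F4, but it is a preference and not a certainty, which is why it is only a fallback.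

**Step 11.** The most likely failure is slow attack of the hindered phenolate at the crowded β-carbon. On long reaction or warming, the silyl group could then be transferred to the phenolate or the cyclobutenone could begin to open. The fallback changes the order of events. It sets out from 13, 9, 11 and 16 and comes back at 19. Dichloride 13 is treated with one equivalent of 9 (iPr2NEt, CH2Cl2, −40 °C) to give the monoester chloride F1, and then with 11 to give the unsymmetrical diester F2. Organolithium 16 is added at −78 °C and the lithium alkoxide F3 is silylated with Et3SiCl to give 19. In this order the regiochemistry is no longer enforced. It rests on the electron-poor trichloroaryl ester leaving the carbonyl conjugated to its oxygen, the one next to the dibenzofuranyloxy carbon, the more electrophilic. Any regioisomer would have to be separated.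

**Step 13.** The most likely failures are oxidation of the electron-rich phenolate to a quinone by traces of oxygen in the presence of copper, attack of the B2 oxygen on an ortho chlorine of ring A, or sluggish coupling at the hindered bay-region bromide. The fallback removes one phenol before the cyclisation. It sets out from 22 and comes back at 26. The free B2 hydroxyl of 22 is methylated with Me3SiCHN2 in toluene–MeOH to the methyl ether F11. CsF then gives a single phenolate, the caesium salt F12, which can be cyclised under the same or more forcing copper conditions to the dioxin F13. Hydrogenolysis (H2, Pd/C, Et3N) gives F14, and BBr3 cleaves the extra methyl ether together with the others to give 26.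

**Step 5.** The most likely failure is insertion of palladium into the C–Br bond of 7 or of 8, with loss of the bromine that step 13 needs. The fallback uses no palladium and closes the furan by C–O bond formation. It sets out from 1 and comes back at 9. Dakin oxidation of 1 (H2O2, NaOH) gives the hydroquinone F15, and FeCl3 in water–CH2Cl2 oxidises it to the quinone F16. Acid-promoted addition of 1,3,5-trimethoxybenzene (CF3CO2H, CH2Cl2) should occur at the only unsubstituted quinone carbon that is not an enol ether carbon, the one next to C–Br, and gives the biaryl hydroquinone F17. A Na2S2O4 wash returns any arylquinone to F17. Heating with TsOH in toluene lets the hydroxyl ortho to the biaryl bond displace a methoxy group of the phloroglucinol ring with loss of methanol, giving 9 directly.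

## Further compounds

F1 | step 11 | 3-[(1-bromo-3,7,9-trimethoxydibenzo[b,d]furan-2-yl)oxy]-4-chlorocyclobut-3-ene-1,2-dione | O=C1C(=O)C(Cl)=C1Oc1c(OC)cc2oc3cc(OC)cc(OC)c3c2c1Br
F2 | step 11 | 3-[(1-bromo-3,7,9-trimethoxydibenzo[b,d]furan-2-yl)oxy]-4-(2,4,6-trichloro-3,5-dimethoxyphenoxy)cyclobut-3-ene-1,2-dione | O=C1C(=O)C(Oc2c(Cl)c(OC)c(Cl)c(OC)c2Cl)=C1Oc1c(OC)cc2oc3cc(OC)cc(OC)c3c2c1Br
F3 | step 11 | racemic lithium 2-[(1-bromo-3,7,9-trimethoxydibenzo[b,d]furan-2-yl)oxy]-1-(1-ethoxyethenyl)-4-oxo-3-(2,4,6-trichloro-3,5-dimethoxyphenoxy)cyclobut-2-en-1-olate | [Li]OC1(C(=C)OCC)C(=O)C(Oc2c(Cl)c(OC)c(Cl)c(OC)c2Cl)=C1Oc1c(OC)cc2oc3cc(OC)cc(OC)c3c2c1Br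
F4 | step 12 | 3-[(1-bromo-3,7,9-trimethoxydibenzo[b,d]furan-2-yl)oxy]-4-(3,5-dimethoxyphenoxy)cyclobut-3-ene-1,2-dione | O=C1C(=O)C(Oc2cc(OC)cc(OC)c2)=C1Oc1c(OC)cc2oc3cc(OC)cc(OC)c3c2c1Br
F5 | step 12 | [(Z)-2-ethoxyethenyl]lithium | CCO/C=C\[Li]
F6 | step 12 | racemic lithium 3-[(1-bromo-3,7,9-trimethoxydibenzo[b,d]furan-2-yl)oxy]-2-(3,5-dimethoxyphenoxy)-1-[(Z)-2-ethoxyethenyl]-4-oxocyclobut-2-en-1-olate | [Li]OC1(/C=C\OCC)C(=O)C(Oc2c(OC)cc3oc4cc(OC)cc(OC)c4c3c2Br)=C1Oc1cc(OC)cc(OC)c1
F7 | step 12 | rac-2-[(1-bromo-3,7,9-trimethoxydibenzo[b,d]furan-2-yl)oxy]-3-(3,5-dimethoxyphenoxy)-4-[(Z)-2-ethoxyethenyl]-4-hydroxycyclobut-2-en-1-one | CCO/C=C\C1(O)C(=O)C(Oc2c(OC)cc3oc4cc(OC)cc(OC)c4c3c2Br)=C1Oc1cc(OC)cc(OC)c1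
F8 | step 12 | dienylketene: 2-[(1-bromo-3,7,9-trimethoxydibenzo[b,d]furan-2-yl)oxy]-3-(3,5-dimethoxyphenoxy)-6-ethoxy-4-hydroxyhexa-1,3,5-trien-1-one, (Z)-ethoxyvinyl group cis to the ketene-bearing carbon | O=C=C(Oc1c(OC)cc2oc3cc(OC)cc(OC)c3c2c1Br)/C(Oc1cc(OC)cc(OC)c1)=C(/O)\C=C/OCC
F9 | step 12 | rac-2-[(1-bromo-3,7,9-trimethoxydibenzo[b,d]furan-2-yl)oxy]-3-(3,5-dimethoxyphenoxy)-6-ethoxy-4-hydroxycyclohexa-2,4-dien-1-one | O=C1C(OCC)C=C(O)C(Oc2cc(OC)cc(OC)c2)=C1Oc1c(OC)cc2oc3cc(OC)cc(OC)c3c2c1Br
F10 | step 12 | 2-[(1-bromo-3,7,9-trimethoxydibenzo[b,d]furan-2-yl)oxy]-3-(3,5-dimethoxyphenoxy)-6-ethoxybenzene-1,4-diol | CCOc1cc(O)c(Oc2cc(OC)cc(OC)c2)c(Oc2c(OC)cc3oc4cc(OC)cc(OC)c4c3c2Br)c1O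
F11 | step 13 | methyl ether of 22 at the B2 oxygen | CCOc1cc(OC)c(Oc2c(Cl)c(OC)c(Cl)c(OC)c2Cl)c(Oc2c(OC)cc3oc4cc(OC)cc(OC)c4c3c2Br)c1O[Si](CC)(CC)CC
F12 | step 13 | caesium 2-[(1-bromo-3,7,9-trimethoxydibenzo[b,d]furan-2-yl)oxy]-6-ethoxy-4-methoxy-3-(2,4,6-trichloro-3,5-dimethoxyphenoxy)phenolate | CCOc1cc(OC)c(Oc2c(Cl)c(OC)c(Cl)c(OC)c2Cl)c(Oc2c(OC)cc3oc4cc(OC)cc(OC)c4c3c2Br)c1[O-].[Cs+]
F13 | step 13 | methyl ether of 24 at the B2 oxygen | COc1c(Cl)c(OC)c(Cl)c(Oc2c(OC)cc(OCC)c3c2Oc2c(OC)cc4oc5cc(OC)cc(OC)c5c4c2O3)c1Cl
F14 | step 13 | methyl ether of 25 at the B2 oxygen | COc1cc(OC)cc(Oc2c(OC)cc(OCC)c3c2Oc2c(OC)cc4oc5cc(OC)cc(OC)c5c4c2O3)c1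
F15 | step 5 | 2-bromo-6-methoxybenzene-1,4-diol | COc1cc(O)cc(Br)c1O
F16 | step 5 | 2-bromo-6-methoxycyclohexa-2,5-diene-1,4-dione | COC1=CC(=O)C=C(Br)C1=O
F17 | step 5 | 3-bromo-5-methoxy-2-(2,4,6-trimethoxyphenyl)benzene-1,4-diol | COc1cc(OC)c(-c2c(O)cc(OC)c(O)c2Br)c(OC)c1
A1 | alternative 1 | pentamethyl ether of the target with both ring F hydroxyls free | COc1cc(OC)cc(Oc2c(OC)cc(OC)c3c2Oc2c(OC)cc4oc5cc(O)cc(O)c5c4c2O3)c1
A2 | alternative 1 | O-aryl hydroxylamine of the ring A to ring D tetracycle (pentamethyl ether, O–NH2 on D4) | COc1cc(OC)cc(Oc2c(OC)cc(OC)c3c2Oc2c(OC)cc(ON)cc2O3)c1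
A3 | alternative 1 | phloroglucinol (benzene-1,3,5-triol) | Oc1cc(O)cc(O)c1
A4 | alternative 2 | pentamethyl ether of the target with both ring B hydroxyls free | COc1cc(OC)cc(Oc2c(O)cc(O)c3c2Oc2c(OC)cc4oc5cc(OC)cc(OC)c5c4c2O3)c1
A5 | alternative 2 | dialdehyde with formyl groups on B2 and B4 in place of the hydroxyls (pentamethyl ether) | COc1cc(OC)cc(Oc2c(C=O)cc(C=O)c3c2Oc2c(OC)cc4oc5cc(OC)cc(OC)c5c4c2O3)c1
A6 | alternative 3 | hexamethyl ether of the target with the B2 hydroxyl free | COc1cc(OC)cc(Oc2c(O)cc(OC)c3c2Oc2c(OC)cc4oc5cc(OC)cc(OC)c5c4c2O3)c1
A7 | alternative 3 | open diaryl ether with free B2 phenol, hydrogen on B5 and free hydroxyl on D6 | COc1cc(OC)cc(Oc2c(O)cc(OC)cc2Oc2c(OC)cc3oc4cc(OC)cc(OC)c4c3c2O)c1
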